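I could not carry a final share from one charge to another: at 40.0 min target held 54.3% in the zeta run but 45.8% in the epsilon run.

| flask | substrate | remark | time |
|---|---|---|---|
| zeta | 0.75 M | run made earlier |  |
| epsilon | 1.1 M | run made earlier |  |
| flask | 1.5 M |  | 1.0 h |

- zeta (time / min: substrate / %, target / %, side product / %): 8.00: 58.6, 30.5, 10.5; 15.0: 33.7, 43.0, 23.3; 20.0: 23.7, 47.8, 29.6; 30.0: 10.4, 52.6, 38.2; 40.0: 3.6, 54.3, 41.1
- epsilon (time / min: substrate / %, target / %, side product / %): 3.00: 83.0, 13.8, 2.6; 10.0: 49.0, 31.3, 18.9; 15.0: 31.6, 38.3, 29.7; 25.0: 12.3, 43.4, 42.9; 40.0: 2.6, 45.8, 50.9

(each reading ± 0.5 percentage points)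

* the species that holds most of what was charged as substrate, at 1.0 h (target / side product / substrate)
* the largest share itself, whichever of these holds it, in percent of the substrate charged

- a species is counted by the substrate in it: one side product counts as two
- the numbers in the tables scatter with a standard deviation of 0.5 percentage points
- what may be going on: substrate -> target; substrate + target -> side product

So I took the proposed steps, substrate → target (constant k) and substrate + target → side product (constant k′), and compared their rates. With C the charge and t target's share, second over first is a·t, where a = k′C/k. Between readings, half the side-product gain is second-step turnover, and that plus the target gain is first-step turnover. Zeta (15.0 min to 30.0 min) read a = 0.914 and epsilon (10.0 min to 25.0 min) 1.33, so k′/k read 1.22 M⁻¹, and the flask got a = 1.82, this competition number being a selectivity factor. Epsilon's substrate was down to 2.6% at 40.0 min, so I reckoned the flask as finished by 1.0 h; then t = (1 − exp(−a(1 + t)/2))/a gave me target 39.5% and side product 60.5%.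

The forecast said side product, 60% (58% to 62%), less than my share, and of its ratio of constants it said “in both runs, which supports the scheme”.

The flask gave side product at 60.0%, with target 39.7% and substrate 0.375%.

    substrate → target (k = 0.0574 min⁻¹)
    substrate + target → side product (k = 0.0690 M⁻¹ min⁻¹)

In the flask at 1.00 h the first step still used substrate 1.4 times as fast as the second, and 1/(a·t) on the flask's target gives 1.38. The flask's turnovers came to 69.6% and 30.0%, so target kept 39.6% and side product, counted double, 60.0%.

For the neighbour with 0.60 M of substrate, a = 0.729 and the same equation gives target 60.6%; that flask held target 60.7% and side product 38.3%.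

(The readings come from a simulation with constants of no real substance; noise was put on by code.)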